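Readings and results are simulated on assumed constants; scatter was added.

Subtract [starting material] from [reagent] before anything else: each event removes one of each, so that difference stays put while the ratio of the two moves.

| setting | larch | cedar | maple | oak | ash |
|---|---|---|---|---|---|
| starting material | 0.500 M | 0.300 M | 0.500 M | 0.500 M | 0.500 M |
| reagent | 0.600 M | 0.400 M | 1.80 M | 0.600 M | 0.200 M |
| free catalyst | 0.00500 M | 0.00500 M | 0.00500 M | 0.0150 M | 0.0100 M |
| time |  |  |  |  | 8.6 h |

- larch run (time / h: [product] / M): 0.65: 0.147; 2.0: 0.291; 3.8: 0.371; 6.0: 0.418; 8.6: 0.454
- cedar run (time / h: [product] / M): 0.65: 0.065; 2.0: 0.159; 3.8: 0.202; 6.0: 0.234; 8.6: 0.254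
- maple run (time / h: [product] / M): 0.65: 0.332; 2.0: 0.475; 3.8: 0.497; 6.0: 0.501; 8.6: 0.496
- oak run (time / h: [product] / M): 0.65: 0.183; 2.0: 0.362; 3.8: 0.442; 6.0: 0.478; 8.6: 0.485

(each reading ± 0.003 M)

- how the opening rate goes with [reagent] round the charge of the larch run: the exponent of the rate at two percent of starting material gone to product
- how the opening rate goes with [free catalyst] round the charge of the larch run: the exponent of the rate at two percent of starting material gone to product
- the cedar run starts with 0.200 M less of starting material and of reagent than the larch run, and with no product. Compared where both hold the same amount of starting material, once fifteen percent of what the cedar run was charged with has turned into product, is the cedar run faster, slower or alike (within a tenth)?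
- product in the ash run at 8.6 h, as a share of the starting material charged

- Overall: starting material + reagent -> product, with free catalyst as catalyst.
- Constant volume, constant temperature.
- The analysis sees a species whether free or bound.
- An order is taken over about fifteen percent of the charge, up and down.

If the rate is k[starting material][reagent], the ratio shifts exponentially, and I fold the givens into one number. I call it the reach: k times the time times that difference, taken positive. The ratio of the scarcer species to the more plentiful one falls by the factor exp(reach). The larch run at 3.8 h gives k = 1.03 M⁻¹ h⁻¹. The maple run, with 1.80 M of reagent against 0.600 M, gives 1.05 M⁻¹ h⁻¹ at 0.65 h, so I take the order in reagent as 1.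

The cedar charge holds what the larch run holds of starting material and reagent after 0.200 M has reacted, 0.300 M and 0.400 M, and its reading at 6.0 h gives 1.06 M⁻¹ h⁻¹, so I expect the two to be alike.

One number fails on the oak run, whose first reading gives 1.41 M⁻¹ h⁻¹ against 1.03 M⁻¹ h⁻¹ from the first larch reading. Across that catalyst change the exponent is 0.286. The oak value climbs to 2.16 M⁻¹ h⁻¹ at 3.8 h, so I read the opening as lower still and commit to an order in catalyst below that exponent.

In the ash run reagent is the limiting reagent, and the larch k gives 2.66 for the reach, k times the time times the difference of the two charges. The ratio of reagent to starting material then falls to 0.0280, which by my reckoning leaves 0.00865 M of reagent, so a reagent molecule has a 4.32 % chance of surviving. That makes my figure for product 38.3 % of the starting material charged.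

The forecast gives 1 for reagent, 0.8 for catalyst, alike for the cedar comparison and 39.3 % for the ash run, which is higher than mine. It parts from me on catalyst, on the ground that “At high catalyst and high substrate something is sequestering it”.

The flask gives 1.0 for reagent, 0.060 for catalyst, alike for the cedar comparison and 38.9 % for the ash run.

    free catalyst + starting material ⇌ catalyst-substrate complex, settled at all times (29.90 M⁻¹)
    free catalyst + reagent ⇌ catalyst-reagent complex, settled at all times (0.2670 M⁻¹)
    catalyst-substrate complex + catalyst-reagent complex → product + 2 free catalyst (43920 M⁻¹ h⁻¹)
    free catalyst + reagent → spent catalyst + reagent (4.464 M⁻¹ h⁻¹)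
    starting material + reagent → product (1.001 M⁻¹ h⁻¹)

The ash result corresponds to a reach of 3.10 against my 2.66. The uncatalysed reaction of starting material with reagent carries most of the ash run: with that step removed, product there falls from 38.9 % to 13.8 %, and the order in catalyst round the larch charge climbs from 0.060 to 3.0. In the maple run, a quarter of the starting material needs a reach of 0.216, which at the larch k means 0.161 h, and the maple run took 0.161 h.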